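## Retrosynthetic overview

1. Target 40 ⇒ nona-O-methyl ether 39 (BBr3) ⇒ Suzuki–Miyaura cut of the stilbene at the bond between the vinyl group and C6 of ring B, giving aryl chloride 26 (units 2 and 3) and styryl MIDA boronate 37 (unit 1, from aryl chloride 35 and the bis-boron vinyl reagent 36).
2. The three C3–aryl bonds ⇒ decarboxylative arylation of trans dihydrobenzofuran-3-carboxylic acids: C3(unit 2)–C4(ring C) from acid 10 and bromide 23, and the two 3,5-dimethoxyphenyl groups from acids 25 and 34 with bromide 11.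
3. Each dihydrofuran ring ⇒ C2–C3 cut to an aryldiazoacetate with an ortho 4-methoxybenzyl ether (7, 21, 31), closed by dirhodium-carbene C–H insertion and then epimerised at C3 to trans; the arylacetates 6 and 30 come from aryl bromides and one batch of the Reformatsky reagent 5.
4. Feature the plan rests on: in the central dihydrobenzofuran (unit 2, ring B) C2 is a CH bonded to O1 and to a 4-oxyphenyl ring, and C3 sits on ring carbon C3a ortho to O1, so a carbene at C3 reaches this doubly activated C–H through a five-membered transition state. Unit 2 is (2R,3R) while units 1 (ring A, 7-OH) and 3 (ring C, 6-OH) are (2S,3S), so each ring is set by its own catalyst enantiomer.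
5. Ring order: furan of unit 2 (step 5), furan of unit 3 (step 14), union and arylation (steps 15–17), furan of unit 1 (step 22), stilbene (step 26), deprotection (step 27).

Key step: step 5

Remark: the sense of induction is assigned by analogy with related ortho-(benzyloxy)aryldiazoacetates, Rh2(S-PTTL)4 being expected to give (2R) and Rh2(R-PTTL)4 (2S); should the first insertion show the opposite sense, the two catalysts are exchanged between step 5 and steps 14 and 22.

## Route

### Unit 2 (central ring B)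

Step 1
Reactants: 1 2-bromo-5-chlorophenol; 2 4-methoxybenzyl chloride
Product: 3 1-bromo-4-chloro-2-[(4-methoxybenzyl)oxy]benzene
Conditions: K2CO3, DMF, 60 °C
Reagents that add atoms: none
Why: Williamson ether synthesis, in which the phenoxide formed with K2CO3 displaces the benzylic chloride by SN2 and no other nucleophilic site is present.

Step 2
Reactants: 4 methyl bromoacetate
Product: 5 (2-methoxy-2-oxoethyl)zinc bromide (Reformatsky reagent as a titrated THF solution)
Conditions: Zn dust (1.5 equiv), TMSCl (5 mol%), THF, 40 °C; decanted from excess Zn under argon, titrated with I2, kept at 0 °C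
Reagents that add atoms: zinc, [Zn]
Why: Reformatsky reagent formation, in which zinc metal activated by TMSCl inserts into the C–Br bond of the α-bromo ester to give the bromozinc ester enolate, which should keep in cold THF under argon so that one batch serves steps 3 and 20.

Step 3
Reactants: 3 1-bromo-4-chloro-2-[(4-methoxybenzyl)oxy]benzene; 5 (2-methoxy-2-oxoethyl)zinc bromide
Product: 6 methyl 2-{4-chloro-2-[(4-methoxybenzyl)oxy]phenyl}acetate
Conditions: 5 (1.3 equiv, THF solution from step 2), Pd(dba)2 (2 mol%), XPhos (4 mol%), THF, 40 °C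
Reagents that add atoms: none
Why: Negishi-type coupling of a Reformatsky reagent (palladium-catalysed α-arylation of a zinc ester enolate), in which zerovalent palladium adds to C–Br much faster than to C–Cl and the neutral zinc enolate leaves the benzyl ether and the ester alone.

Step 4
Reactants: 6 methyl 2-{4-chloro-2-[(4-methoxybenzyl)oxy]phenyl}acetate
Product: 7 methyl 2-{4-chloro-2-[(4-methoxybenzyl)oxy]phenyl}-2-diazoacetate
Conditions: 4-acetamidobenzenesulfonyl azide (1.3 equiv), DBU (1.5 equiv), MeCN, 0 °C → rt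
Reagents that add atoms: 4-acetamidobenzenesulfonyl azide, CC(=O)Nc1ccc(cc1)S(=O)(=O)N=[N+]=[N-]
Why: Regitz diazo transfer, in which DBU deprotonates the benzylic ester CH2, the enolate attacks the terminal nitrogen of the sulfonyl azide and loss of the sulfonamide leaves the donor–acceptor diazo ester.

Step 5
Reactants: 7 methyl 2-{4-chloro-2-[(4-methoxybenzyl)oxy]phenyl}-2-diazoacetate
Product: 9 methyl (2R,3R)-6-chloro-2-(4-methoxyphenyl)-2,3-dihydrobenzofuran-3-carboxylate (trans), via cis ester 8 (not isolated)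
Conditions: Rh2(S-PTTL)4 (dirhodium tetrakis[N-phthaloyl-(S)-tert-leucinate], 1 mol%), toluene, −78 °C, slow addition of 7; then NaOMe (0.3 equiv), MeOH/THF, 0 °C → rt
Reagents that add atoms: none
Why: Rh2(S-PTTL)4 takes N2 out of 7 and gives an electrophilic donor–acceptor carbene of divalent rhodium at the future C3, which inserts into one of the two enantiotopic C–H bonds of the OCH2 group of the 4-methoxybenzyl ether in a concerted, asynchronous three-centre step with hydride-shift character, the developing positive charge sitting on a carbon stabilised by both the ether oxygen and the 4-methoxyphenyl ring. The closest known reaction type is the intramolecular C–H insertion of ortho-(benzyloxy)aryldiazoacetates under chiral dirhodium carboxylate catalysis, which gives cis 2-aryl-2,3-dihydrobenzofuran-3-carboxylates. The furan ring O1–C2–C3–C3a–C7a closes by 1,5-insertion through a five-membered transition state, the only mode open because the carbene carbon and the OCH2 group sit on neighbouring carbons of ring B, and the new bond is C2–C3. C2 is controlled by the chiral phthalimido carboxylate ligands, which select the hydrogen to be replaced and the carbene face and should give (2R) with the ester cis (8); C3 is then controlled thermodynamically, because catalytic methoxide enolises the ester and reprotonation places CO2Me anti to the C2 aryl group, giving (2R,3R)-9. C2 is not touched in this equilibration, since it bears no acidic hydrogen and its C2–O1 bond lies near the nodal plane of the enolate, so ring opening by β-elimination is not expected. The step needs insertion to win over carbene dimerisation and attack on the anisyl ring, and needs the C–Cl bond to stay intact; the five-membered geometry, slow addition at −78 °C and the inertness of aryl chlorides toward rhodium carbenes should secure this.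

Step 6
Reactants: 9 methyl (2R,3R)-6-chloro-2-(4-methoxyphenyl)-2,3-dihydrobenzofuran-3-carboxylate
Product: 10 (2R,3R)-6-chloro-2-(4-methoxyphenyl)-2,3-dihydrobenzofuran-3-carboxylic acid
Conditions: LiOH·H2O (3 equiv), THF/MeOH/H2O, 0 °C → rt; then 1 M HCl to pH 3, 0 °C
Reagents that add atoms: lithium hydroxide, [Li+].[OH-]
Why: Ester saponification, which cannot change C3 because the trans ester is already the thermodynamic isomer, while C2 has no acidic hydrogen and the brief cold acidification spares the benzylic C2–O1 bond.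

### Unit 3 (ring C)

Step 7
Reactants: 11 1-bromo-3,5-dimethoxybenzene
Product: 13 2-bromo-4,6-dimethoxybenzaldehyde, via aryl iminium chloride 12 (not isolated)
Conditions: POCl3 (1.5 equiv), DMF, 0 → 90 °C; then H2O, 0 °C → rt
Reagents that add atoms: N,N-dimethylformamide, CN(C)C=O; water, O
Why: Vilsmeier–Haack formylation, in which the chloroiminium ion attacks the ring carbon para to one methoxy group and ortho to the other (next to bromine) in preference to the more hindered carbon between the two methoxy groups, and water then hydrolyses the iminium salt 12.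

Step 8
Reactants: 13 2-bromo-4,6-dimethoxybenzaldehyde
Product: 14 2-bromo-6-hydroxy-4-methoxybenzaldehyde
Conditions: BCl3 (1.2 equiv), CH2Cl2, −78 → 0 °C; then H2O
Reagents that add atoms: none
Why: Chelation-controlled Lewis-acid demethylation, in which boron bound between the formyl oxygen and the ortho methoxy oxygen activates only that methyl group for attack by chloride, so the para methoxy group is kept.

Step 9
Reactants: 14 2-bromo-6-hydroxy-4-methoxybenzaldehyde; 2 4-methoxybenzyl chloride
Product: 15 2-bromo-4-methoxy-6-[(4-methoxybenzyl)oxy]benzaldehyde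
Conditions: K2CO3, DMF, 60 °C
Reagents that add atoms: none
Why: Williamson ether synthesis on the only phenol, the aldehyde and the aryl bromide being inert to carbonate.

Step 10
Reactants: 15 2-bromo-4-methoxy-6-[(4-methoxybenzyl)oxy]benzaldehyde
Product: 16 (RS)-1-{2-bromo-4-methoxy-6-[(4-methoxybenzyl)oxy]phenyl}-2,2,2-trichloroethanol
Conditions: Cl3CCO2Na (1.5 equiv), Cl3CCO2H (1.5 equiv), DMF, 0 °C → rt
Reagents that add atoms: sodium trichloroacetate, [Na+].[O-]C(=O)C(Cl)(Cl)Cl
Why: Decarboxylative trichloromethylation of an aldehyde (the carbinol-forming stage of the Jocic–Reeve homologation), in which trichloroacetate loses CO2, the trichloromethyl anion adds to the formyl group and the buffered acid traps the alkoxide without harming the benzyl ether; the new carbinol centre is racemic and is removed in step 11.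

Step 11
Reactants: 16 (RS)-1-{2-bromo-4-methoxy-6-[(4-methoxybenzyl)oxy]phenyl}-2,2,2-trichloroethanol
Product: 19 2-{2-bromo-4-methoxy-6-[(4-methoxybenzyl)oxy]phenyl}acetic acid, via dichlorooxirane 17 (not isolated), via arylacetyl chloride 18 (not isolated)
Conditions: NaBH4 (2.5 equiv), NaOH (5 equiv), t-BuOH, 55 °C; then 1 M HCl, 0 °C
Reagents that add atoms: sodium hydroxide, [Na+].[OH-]
Why: Reductive Jocic–Reeve one-carbon homologation, in which hydroxide closes the carbinol to the gem-dichlorooxirane 17, hydride opens it at the activated benzylic carbon to the acyl chloride 18 and hydroxide hydrolyses this to the arylacetate, conditions that leave the aryl bromide and both ethers untouched.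

Step 12
Reactants: 19 2-{2-bromo-4-methoxy-6-[(4-methoxybenzyl)oxy]phenyl}acetic acid
Product: 20 methyl 2-{2-bromo-4-methoxy-6-[(4-methoxybenzyl)oxy]phenyl}acetate
Conditions: MeI (1.5 equiv), K2CO3, DMF, rt
Reagents that add atoms: iodomethane, CI
Why: O-alkylation of a carboxylate by SN2 on iodomethane, a neutral-to-basic esterification that avoids acid near the 4-methoxybenzyl ether.

Step 13
Reactants: 20 methyl 2-{2-bromo-4-methoxy-6-[(4-methoxybenzyl)oxy]phenyl}acetate
Product: 21 methyl 2-{2-bromo-4-methoxy-6-[(4-methoxybenzyl)oxy]phenyl}-2-diazoacetate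
Conditions: 4-acetamidobenzenesulfonyl azide (1.5 equiv), DBU (2 equiv), MeCN, 0 °C → rt
Reagents that add atoms: 4-acetamidobenzenesulfonyl azide, CC(=O)Nc1ccc(cc1)S(=O)(=O)N=[N+]=[N-]
Why: Regitz diazo transfer as in step 4, expected to be slower because the two ortho substituents twist the enolate out of conjugation, hence the larger excess of base and azide.

Step 14
Reactants: 21 methyl 2-{2-bromo-4-methoxy-6-[(4-methoxybenzyl)oxy]phenyl}-2-diazoacetate
Product: 23 methyl (2S,3S)-4-bromo-6-methoxy-2-(4-methoxyphenyl)-2,3-dihydrobenzofuran-3-carboxylate (trans), via cis ester 22 (not isolated)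
Conditions: Rh2(R-PTTL)4 (2 mol%), toluene, −78 → −40 °C, slow addition of 21; then NaOMe (0.3 equiv), MeOH/THF, 0 °C → rt
Reagents that add atoms: none
Why: The same intramolecular carbene C–H insertion into the benzylic ether CH2 as in step 5, now with the enantiomeric catalyst so that the ligands should set (2S), after which methoxide epimerises C3 of the cis ester 22 to the trans (2S,3S) ester, the C–Br bond being inert to the rhodium carbene.

### Union of units 2 and 3

Step 15
Reactants: 10 (2R,3R)-6-chloro-2-(4-methoxyphenyl)-2,3-dihydrobenzofuran-3-carboxylic acid; 23 methyl (2S,3S)-4-bromo-6-methoxy-2-(4-methoxyphenyl)-2,3-dihydrobenzofuran-3-carboxylate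
Product: 24 methyl (2S,3S)-4-[(2R,3R)-6-chloro-2-(4-methoxyphenyl)-2,3-dihydrobenzofuran-3-yl]-6-methoxy-2-(4-methoxyphenyl)-2,3-dihydrobenzofuran-3-carboxylate
Conditions: NiCl2·glyme (10 mol%), dtbbpy (15 mol%), Ir[dF(CF3)ppy]2(dtbbpy)PF6 (2 mol%), Cs2CO3 (1.5 equiv), DMF, blue LEDs (450 nm), 25 °C
Reagents that add atoms: none
Why: Metallaphotoredox decarboxylative arylation, in which the excited iridium photocatalyst oxidises the caesium carboxylate of 10, loss of CO2 gives the secondary benzylic C3 radical, the arylnickel bromide formed from 23 and zerovalent nickel captures it and reductive elimination forms C3(unit 2)–C4(ring C) on the face anti to the C2 aryl group, so unit 2 should emerge trans (2R,3R) while the C–Cl bond and the stereocentres of 23 are not involved.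

Step 16
Reactants: 24 methyl (2S,3S)-4-[(2R,3R)-6-chloro-2-(4-methoxyphenyl)-2,3-dihydrobenzofuran-3-yl]-6-methoxy-2-(4-methoxyphenyl)-2,3-dihydrobenzofuran-3-carboxylate
Product: 25 (2S,3S)-4-[(2R,3R)-6-chloro-2-(4-methoxyphenyl)-2,3-dihydrobenzofuran-3-yl]-6-methoxy-2-(4-methoxyphenyl)-2,3-dihydrobenzofuran-3-carboxylic acid
Conditions: LiOH·H2O (5 equiv), THF/MeOH/H2O, 45 °C; then 1 M HCl to pH 3, 0 °C
Reagents that add atoms: lithium hydroxide, [Li+].[OH-]
Why: Saponification of the hindered ester, in which the only enolisable centre (C3 of unit 3) is already trans and the diarylmethine C3 of unit 2 is not acidic enough to epimerise.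

Step 17
Reactants: 25 (2S,3S)-4-[(2R,3R)-6-chloro-2-(4-methoxyphenyl)-2,3-dihydrobenzofuran-3-yl]-6-methoxy-2-(4-methoxyphenyl)-2,3-dihydrobenzofuran-3-carboxylic acid; 11 1-bromo-3,5-dimethoxybenzene
Product: 26 (2R,3R)-6-chloro-3-[(2S,3S)-3-(3,5-dimethoxyphenyl)-6-methoxy-2-(4-methoxyphenyl)-2,3-dihydrobenzofuran-4-yl]-2-(4-methoxyphenyl)-2,3-dihydrobenzofuran
Conditions: 11 (3 equiv), NiCl2·glyme (10 mol%), dtbbpy (15 mol%), Ir[dF(CF3)ppy]2(dtbbpy)PF6 (2 mol%), Cs2CO3 (1.5 equiv), DMF, blue LEDs (450 nm), 25 °C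
Reagents that add atoms: none
Why: The same metallaphotoredox decarboxylative arylation, now with an unhindered aryl bromide in excess, in which the planar C3 radical of unit 3 is arylated anti to its C2 aryl group to give the trans (2S,3S) ring while the aryl chloride of unit 2 does not add to zerovalent nickel under these conditions.

### Unit 1 (ring A)

Step 18
Reactants: 27 4-chloro-2-methoxyphenol
Product: 28 2-bromo-4-chloro-6-methoxyphenol
Conditions: NBS (1.05 equiv), MeCN, 0 °C → rt
Reagents that add atoms: N-bromosuccinimide, BrN1C(=O)CCC1=O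
Why: Electrophilic aromatic bromination directed by the hydroxyl group, whose para position is blocked by chlorine so that the single free ortho carbon is brominated.

Step 19
Reactants: 28 2-bromo-4-chloro-6-methoxyphenol; 2 4-methoxybenzyl chloride
Product: 29 1-bromo-5-chloro-3-methoxy-2-[(4-methoxybenzyl)oxy]benzene
Conditions: K2CO3, DMF, 60 °C
Reagents that add atoms: none
Why: Williamson ether synthesis, the flanked phenoxide still being a good nucleophile toward the reactive benzylic chloride.

Step 20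
Reactants: 29 1-bromo-5-chloro-3-methoxy-2-[(4-methoxybenzyl)oxy]benzene; 5 (2-methoxy-2-oxoethyl)zinc bromide
Product: 30 methyl 2-{5-chloro-3-methoxy-2-[(4-methoxybenzyl)oxy]phenyl}acetate
Conditions: 5 (1.3 equiv, THF solution from step 2), Pd(dba)2 (2 mol%), XPhos (4 mol%), THF, 40 °C
Reagents that add atoms: none
Why: Negishi-type coupling of the Reformatsky reagent as in step 3, selective for C–Br over C–Cl.

Step 21
Reactants: 30 methyl 2-{5-chloro-3-methoxy-2-[(4-methoxybenzyl)oxy]phenyl}acetate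
Product: 31 methyl 2-{5-chloro-3-methoxy-2-[(4-methoxybenzyl)oxy]phenyl}-2-diazoacetate
Conditions: 4-acetamidobenzenesulfonyl azide (1.3 equiv), DBU (1.5 equiv), MeCN, 0 °C → rt
Reagents that add atoms: 4-acetamidobenzenesulfonyl azide, CC(=O)Nc1ccc(cc1)S(=O)(=O)N=[N+]=[N-]
Why: Regitz diazo transfer to the arylacetate as in step 4.

Step 22
Reactants: 31 methyl 2-{5-chloro-3-methoxy-2-[(4-methoxybenzyl)oxy]phenyl}-2-diazoacetate
Product: 33 methyl (2S,3S)-5-chloro-7-methoxy-2-(4-methoxyphenyl)-2,3-dihydrobenzofuran-3-carboxylate (trans), via cis ester 32 (not isolated)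
Conditions: Rh2(R-PTTL)4 (1 mol%), toluene, −78 °C, slow addition of 31; then NaOMe (0.3 equiv), MeOH/THF, 0 °C → rt
Reagents that add atoms: none
Why: The intramolecular carbene C–H insertion of step 5 run with the enantiomeric catalyst, whose ligands should set (2S) in the cis ester 32, followed by methoxide epimerisation of C3 to the trans (2S,3S) ester.

Step 23
Reactants: 33 methyl (2S,3S)-5-chloro-7-methoxy-2-(4-methoxyphenyl)-2,3-dihydrobenzofuran-3-carboxylate
Product: 34 (2S,3S)-5-chloro-7-methoxy-2-(4-methoxyphenyl)-2,3-dihydrobenzofuran-3-carboxylic acid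
Conditions: LiOH·H2O (3 equiv), THF/MeOH/H2O, 0 °C → rt; then 1 M HCl to pH 3, 0 °C
Reagents that add atoms: lithium hydroxide, [Li+].[OH-]
Why: Ester saponification of the thermodynamic trans ester, as in step 6.

Step 24
Reactants: 34 (2S,3S)-5-chloro-7-methoxy-2-(4-methoxyphenyl)-2,3-dihydrobenzofuran-3-carboxylic acid; 11 1-bromo-3,5-dimethoxybenzene
Product: 35 (2S,3S)-5-chloro-3-(3,5-dimethoxyphenyl)-7-methoxy-2-(4-methoxyphenyl)-2,3-dihydrobenzofuran
Conditions: 11 (1.5 equiv), NiCl2·glyme (10 mol%), dtbbpy (15 mol%), Ir[dF(CF3)ppy]2(dtbbpy)PF6 (2 mol%), Cs2CO3 (1.5 equiv), DMF, blue LEDs (450 nm), 25 °C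
Reagents that add atoms: none
Why: Metallaphotoredox decarboxylative arylation as in step 15, in which the benzylic C3 radical is arylated anti to the C2 aryl group to give the trans (2S,3S) ring and the aryl chloride is kept.

Step 25
Reactants: 35 (2S,3S)-5-chloro-3-(3,5-dimethoxyphenyl)-7-methoxy-2-(4-methoxyphenyl)-2,3-dihydrobenzofuran; 36 6-methyl-2-[(E)-2-(4,4,5,5-tetramethyl-1,3,2-dioxaborolan-2-yl)ethenyl]-1,3,6,2-dioxazaborocane-4,8-dione
Product: 37 2-{(E)-2-[(2S,3S)-3-(3,5-dimethoxyphenyl)-7-methoxy-2-(4-methoxyphenyl)-2,3-dihydrobenzofuran-5-yl]ethenyl}-6-methyl-1,3,6,2-dioxazaborocane-4,8-dione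
Conditions: Pd(OAc)2 (5 mol%), SPhos (10 mol%), K3PO4 (anhydrous, 3 equiv), dioxane, 80 °C
Reagents that add atoms: none
Why: Suzuki–Miyaura coupling that is chemoselective between two boron groups, since under anhydrous base only the trigonal pinacol boronate of 36 transmetalates while the tetracoordinate MIDA boronate stays masked, the dialkylbiarylphosphine lets zerovalent palladium add to the electron-rich aryl chloride and the E geometry is retained.

### Endgame

Step 26
Reactants: 26 (2R,3R)-6-chloro-3-[(2S,3S)-3-(3,5-dimethoxyphenyl)-6-methoxy-2-(4-methoxyphenyl)-2,3-dihydrobenzofuran-4-yl]-2-(4-methoxyphenyl)-2,3-dihydrobenzofuran; 37 styryl MIDA boronate of unit 1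
Product: 39 nona-O-methyl ether of the target [(2S,3S)-3-(3,5-dimethoxyphenyl)-5-{(E)-2-[(2R,3R)-3-[(2S,3S)-3-(3,5-dimethoxyphenyl)-6-methoxy-2-(4-methoxyphenyl)-2,3-dihydrobenzofuran-4-yl]-2-(4-methoxyphenyl)-2,3-dihydrobenzofuran-6-yl]ethenyl}-7-methoxy-2-(4-methoxyphenyl)-2,3-dihydrobenzofuran], via styrylboronic acid 38 (not isolated)
Conditions: Pd(OAc)2 (5 mol%), SPhos (10 mol%), K3PO4 (7.5 equiv), dioxane/H2O 5:1, degassed, 60–80 °C
Reagents that add atoms: none
Why: Slow-release Suzuki–Miyaura coupling, in which aqueous K3PO4 hydrolyses the MIDA boronate gradually to the boronic acid 38 that couples with the unhindered aryl chloride of 26 with retention of the E geometry before it can protodeboronate, no stereocentre lying near the reacting carbons.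

Step 27
Reactants: 39 nona-O-methyl ether of the target
Product: 40 CNP0265934.1 (5-[(2S,3S)-5-{(E)-2-[(2R,3R)-3-[(2S,3S)-3-(3,5-dihydroxyphenyl)-6-hydroxy-2-(4-hydroxyphenyl)-2,3-dihydrobenzofuran-4-yl]-2-(4-hydroxyphenyl)-2,3-dihydrobenzofuran-6-yl]ethenyl}-7-hydroxy-2-(4-hydroxyphenyl)-2,3-dihydrobenzofuran-3-yl]benzene-1,3-diol)
Conditions: BBr3 (20 equiv), CH2Cl2, −78 → 0 °C; then MeOH, aq. NaHCO3
Reagents that add atoms: none
Why: Lewis-acid cleavage of aryl methyl ethers, in which boron binds each methoxy oxygen and bromide removes the methyl group by SN2; should a C2–O1 bond open reversibly through a para-quinone methide it is expected to reclose to the trans ring dictated by the untouched C3 centre, and no aryl ring is placed for cyclisation onto the stilbene.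

## Compound list

1 | 2-bromo-5-chlorophenol | Oc1cc(Cl)ccc1Br | starting material
2 | 4-methoxybenzyl chloride | COc1ccc(CCl)cc1 | starting material
3 | 1-bromo-4-chloro-2-[(4-methoxybenzyl)oxy]benzene | COc1ccc(COc2cc(Cl)ccc2Br)cc1 | intermediate
4 | methyl bromoacetate | COC(=O)CBr | starting material
5 | (2-methoxy-2-oxoethyl)zinc bromide (Reformatsky reagent, THF solution) | COC(=O)C[Zn]Br | intermediate
6 | methyl 2-{4-chloro-2-[(4-methoxybenzyl)oxy]phenyl}acetate | COC(=O)Cc1ccc(Cl)cc1OCc1ccc(OC)cc1 | intermediate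
7 | methyl 2-{4-chloro-2-[(4-methoxybenzyl)oxy]phenyl}-2-diazoacetate | COC(=O)C(=[N+]=[N-])c1ccc(Cl)cc1OCc1ccc(OC)cc1 | intermediate
8 | methyl (2R,3S)-6-chloro-2-(4-methoxyphenyl)-2,3-dihydrobenzofuran-3-carboxylate (cis) | Clc1ccc2c(c1)O[C@@H](c1ccc(OC)cc1)[C@H]2C(=O)OC | intermediate
9 | methyl (2R,3R)-6-chloro-2-(4-methoxyphenyl)-2,3-dihydrobenzofuran-3-carboxylate (trans) | Clc1ccc2c(c1)O[C@@H](c1ccc(OC)cc1)[C@@H]2C(=O)OC | intermediate
10 | (2R,3R)-6-chloro-2-(4-methoxyphenyl)-2,3-dihydrobenzofuran-3-carboxylic acid | Clc1ccc2c(c1)O[C@@H](c1ccc(OC)cc1)[C@@H]2C(=O)O | intermediate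
11 | 1-bromo-3,5-dimethoxybenzene | COc1cc(Br)cc(OC)c1 | starting material
12 | N-[(2-bromo-4,6-dimethoxyphenyl)methylidene]-N-methylmethanaminium chloride | COc1cc(Br)c(C=[N+](C)C)c(OC)c1.[Cl-] | intermediate
13 | 2-bromo-4,6-dimethoxybenzaldehyde | COc1cc(Br)c(C=O)c(OC)c1 | intermediate
14 | 2-bromo-6-hydroxy-4-methoxybenzaldehyde | COc1cc(O)c(C=O)c(Br)c1 | intermediate
15 | 2-bromo-4-methoxy-6-[(4-methoxybenzyl)oxy]benzaldehyde | COc1ccc(COc2cc(OC)cc(Br)c2C=O)cc1 | intermediate
16 | (RS)-1-{2-bromo-4-methoxy-6-[(4-methoxybenzyl)oxy]phenyl}-2,2,2-trichloroethanol | COc1ccc(COc2cc(OC)cc(Br)c2C(O)C(Cl)(Cl)Cl)cc1 | intermediate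
17 | (RS)-3-{2-bromo-4-methoxy-6-[(4-methoxybenzyl)oxy]phenyl}-2,2-dichlorooxirane | COc1ccc(COc2cc(OC)cc(Br)c2C3OC3(Cl)Cl)cc1 | intermediate
18 | 2-{2-bromo-4-methoxy-6-[(4-methoxybenzyl)oxy]phenyl}acetyl chloride | COc1ccc(COc2cc(OC)cc(Br)c2CC(=O)Cl)cc1 | intermediate
19 | 2-{2-bromo-4-methoxy-6-[(4-methoxybenzyl)oxy]phenyl}acetic acid | COc1ccc(COc2cc(OC)cc(Br)c2CC(=O)O)cc1 | intermediate
20 | methyl 2-{2-bromo-4-methoxy-6-[(4-methoxybenzyl)oxy]phenyl}acetate | COc1ccc(COc2cc(OC)cc(Br)c2CC(=O)OC)cc1 | intermediate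
21 | methyl 2-{2-bromo-4-methoxy-6-[(4-methoxybenzyl)oxy]phenyl}-2-diazoacetate | COc1ccc(COc2cc(OC)cc(Br)c2C(=[N+]=[N-])C(=O)OC)cc1 | intermediate
22 | methyl (2S,3R)-4-bromo-6-methoxy-2-(4-methoxyphenyl)-2,3-dihydrobenzofuran-3-carboxylate (cis) | COc1cc(Br)c2c(c1)O[C@H](c1ccc(OC)cc1)[C@@H]2C(=O)OC | intermediate
23 | methyl (2S,3S)-4-bromo-6-methoxy-2-(4-methoxyphenyl)-2,3-dihydrobenzofuran-3-carboxylate (trans) | COc1cc(Br)c2c(c1)O[C@H](c1ccc(OC)cc1)[C@H]2C(=O)OC | intermediate
24 | methyl (2S,3S)-4-[(2R,3R)-6-chloro-2-(4-methoxyphenyl)-2,3-dihydrobenzofuran-3-yl]-6-methoxy-2-(4-methoxyphenyl)-2,3-dihydrobenzofuran-3-carboxylate | Clc1ccc2c(c1)O[C@@H](c1ccc(OC)cc1)[C@@H]2c1cc(OC)cc2c1[C@H](C(=O)OC)[C@@H](c1ccc(OC)cc1)O2 | intermediate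
25 | (2S,3S)-4-[(2R,3R)-6-chloro-2-(4-methoxyphenyl)-2,3-dihydrobenzofuran-3-yl]-6-methoxy-2-(4-methoxyphenyl)-2,3-dihydrobenzofuran-3-carboxylic acid | Clc1ccc2c(c1)O[C@@H](c1ccc(OC)cc1)[C@@H]2c1cc(OC)cc2c1[C@H](C(=O)O)[C@@H](c1ccc(OC)cc1)O2 | intermediate
26 | (2R,3R)-6-chloro-3-[(2S,3S)-3-(3,5-dimethoxyphenyl)-6-methoxy-2-(4-methoxyphenyl)-2,3-dihydrobenzofuran-4-yl]-2-(4-methoxyphenyl)-2,3-dihydrobenzofuran | Clc1ccc2c(c1)O[C@@H](c1ccc(OC)cc1)[C@@H]2c1cc(OC)cc2c1[C@H](c1cc(OC)cc(OC)c1)[C@@H](c1ccc(OC)cc1)O2 | intermediate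
27 | 4-chloro-2-methoxyphenol | COc1cc(Cl)ccc1O | starting material
28 | 2-bromo-4-chloro-6-methoxyphenol | COc1cc(Cl)cc(Br)c1O | intermediate
29 | 1-bromo-5-chloro-3-methoxy-2-[(4-methoxybenzyl)oxy]benzene | COc1ccc(COc2c(Br)cc(Cl)cc2OC)cc1 | intermediate
30 | methyl 2-{5-chloro-3-methoxy-2-[(4-methoxybenzyl)oxy]phenyl}acetate | COC(=O)Cc1cc(Cl)cc(OC)c1OCc1ccc(OC)cc1 | intermediate
31 | methyl 2-{5-chloro-3-methoxy-2-[(4-methoxybenzyl)oxy]phenyl}-2-diazoacetate | COC(=O)C(=[N+]=[N-])c1cc(Cl)cc(OC)c1OCc1ccc(OC)cc1 | intermediate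
32 | methyl (2S,3R)-5-chloro-7-methoxy-2-(4-methoxyphenyl)-2,3-dihydrobenzofuran-3-carboxylate (cis) | COc1cc(Cl)cc2c1O[C@H](c1ccc(OC)cc1)[C@@H]2C(=O)OC | intermediate
33 | methyl (2S,3S)-5-chloro-7-methoxy-2-(4-methoxyphenyl)-2,3-dihydrobenzofuran-3-carboxylate (trans) | COc1cc(Cl)cc2c1O[C@H](c1ccc(OC)cc1)[C@H]2C(=O)OC | intermediate
34 | (2S,3S)-5-chloro-7-methoxy-2-(4-methoxyphenyl)-2,3-dihydrobenzofuran-3-carboxylic acid | COc1cc(Cl)cc2c1O[C@H](c1ccc(OC)cc1)[C@H]2C(=O)O | intermediate
35 | (2S,3S)-5-chloro-3-(3,5-dimethoxyphenyl)-7-methoxy-2-(4-methoxyphenyl)-2,3-dihydrobenzofuran | COc1cc(Cl)cc2c1O[C@H](c1ccc(OC)cc1)[C@H]2c1cc(OC)cc(OC)c1 | intermediate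
36 | 6-methyl-2-[(E)-2-(4,4,5,5-tetramethyl-1,3,2-dioxaborolan-2-yl)ethenyl]-1,3,6,2-dioxazaborocane-4,8-dione (pinacol boronate / MIDA boronate of (E)-ethene-1,2-diyldiboronic acid) | CN1CC(=O)OB(/C=C/B2OC(C)(C)C(C)(C)O2)OC(=O)C1 | starting material
37 | 2-{(E)-2-[(2S,3S)-3-(3,5-dimethoxyphenyl)-7-methoxy-2-(4-methoxyphenyl)-2,3-dihydrobenzofuran-5-yl]ethenyl}-6-methyl-1,3,6,2-dioxazaborocane-4,8-dione | COc1cc(/C=C/B3OC(=O)CN(C)CC(=O)O3)cc2c1O[C@H](c1ccc(OC)cc1)[C@H]2c1cc(OC)cc(OC)c1 | intermediate
38 | {(E)-2-[(2S,3S)-3-(3,5-dimethoxyphenyl)-7-methoxy-2-(4-methoxyphenyl)-2,3-dihydrobenzofuran-5-yl]ethenyl}boronic acid | COc1cc(/C=C/B(O)O)cc2c1O[C@H](c1ccc(OC)cc1)[C@H]2c1cc(OC)cc(OC)c1 | intermediate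
39 | nona-O-methyl ether of the target (all nine phenols as methyl ethers) | COc1ccc([C@H]2Oc3c(OC)cc(/C=C/c4ccc5c(c4)O[C@@H](c4ccc(OC)cc4)[C@@H]5c4cc(OC)cc5c4[C@H](c4cc(OC)cc(OC)c4)[C@@H](c4ccc(OC)cc4)O5)cc3[C@@H]2c2cc(OC)cc(OC)c2)cc1 | intermediate
40 | CNP0265934.1 | Oc1ccc([C@H]2Oc3c(O)cc(/C=C/c4ccc5c(c4)O[C@@H](c4ccc(O)cc4)[C@@H]5c4cc(O)cc5c4[C@H](c4cc(O)cc(O)c4)[C@@H](c4ccc(O)cc4)O5)cc3[C@@H]2c2cc(O)cc(O)c2)cc1 | target

## Step count and risks

Total step count: 27. Longest linear sequence: 13 steps (steps 7–17, then 26 and 27, from 11).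

Steps most likely to fail:

Step 17. The C3 radical of unit 3 in 25 is flanked by its C2 aryl group and by the peri substituent at C4 (all of unit 2). Its capture by the arylnickel species and the reductive elimination may therefore be slow, so that the radical is reduced or dimerises and the anti selectivity erodes. The fallback sets out from 25 and 11 and comes back at 26. Acid 25 is esterified with N-hydroxyphthalimide (N,N'-diisopropylcarbodiimide, DMAP cat., CH2Cl2) to the redox-active ester 1,3-dioxoisoindolin-2-yl (2S,3S)-4-[(2R,3R)-6-chloro-2-(4-methoxyphenyl)-2,3-dihydrobenzofuran-3-yl]-6-methoxy-2-(4-methoxyphenyl)-2,3-dihydrobenzofuran-3-carboxylate F3. Bromide 11 is converted (Mg, LiCl, THF; then ZnCl2) into (3,5-dimethoxyphenyl)zinc chloride F4. F3 and F4 are then coupled in a nickel-catalysed decarboxylative Negishi-type reaction (NiCl2·glyme, dtbbpy, THF/DMF, 25 °C). Here the arylnickel species is present in high concentration, because it is made by transmetalation and not by a light-limited cycle, and it both releases and captures the radical.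

Step 15. The hindered, electron-rich aryl bromide 23 may add slowly to zerovalent nickel, and its arylnickel species may capture the benzylic radical from 10 slowly, so that the radical is lost to hydrogen abstraction and dimerisation. The fallback sets out from 10 and 23 and comes back at 24. Acid 10 is esterified with N-hydroxyphthalimide (N,N'-diisopropylcarbodiimide, DMAP cat., CH2Cl2) to 1,3-dioxoisoindolin-2-yl (2R,3R)-6-chloro-2-(4-methoxyphenyl)-2,3-dihydrobenzofuran-3-carboxylate F1. Bromide 23 is exchanged to the more reactive methyl (2S,3S)-4-iodo-6-methoxy-2-(4-methoxyphenyl)-2,3-dihydrobenzofuran-3-carboxylate F2 by a copper-catalysed aromatic Finkelstein reaction (CuI, trans-N,N'-dimethylcyclohexane-1,2-diamine, NaI, dioxane, 110 °C). F1 and F2 are then joined by a nickel-catalysed reductive cross-electrophile coupling (NiBr2·glyme, dtbbpy, Zn, DMA, 25 °C). Zinc, not light, turns the cycle over, the aryl iodide adds readily, and the radical is released from the ester next to the nickel centre that must capture it.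

Step 27. Ninefold ether cleavage needs long exposure to BBr3 and the HBr it forms. During it the electron-rich stilbene may be protonated, hydrobrominated or oligomerised, and partly demethylated material may precipitate and be cleaved incompletely. The fallback sets out from 26 and 35 and comes back at 40; it removes the methyl groups before the stilbene exists and on smaller molecules. BBr3 (CH2Cl2, −78 → 0 °C) converts 26 into 5-[(2S,3S)-4-[(2R,3R)-6-chloro-2-(4-hydroxyphenyl)-2,3-dihydrobenzofuran-3-yl]-6-hydroxy-2-(4-hydroxyphenyl)-2,3-dihydrobenzofuran-3-yl]benzene-1,3-diol F5, and 35 into 5-[(2S,3S)-5-chloro-7-hydroxy-2-(4-hydroxyphenyl)-2,3-dihydrobenzofuran-3-yl]benzene-1,3-diol F6. F6 is coupled with 36 (Pd(OAc)2, SPhos, anhydrous K3PO4 in excess, dioxane, 80 °C; these phosphine catalysts tolerate free phenols) to the MIDA boronate of {(E)-2-[(2S,3S)-3-(3,5-dihydroxyphenyl)-7-hydroxy-2-(4-hydroxyphenyl)-2,3-dihydrobenzofuran-5-yl]ethenyl}boronic acid F7. The slow-release Suzuki–Miyaura coupling of F5 with F7 (Pd(OAc)2, SPhos, aq. K3PO4, degassed dioxane/H2O, 60 °C) then proceeds through the free {(E)-2-[(2S,3S)-3-(3,5-dihydroxyphenyl)-7-hydroxy-2-(4-hydroxyphenyl)-2,3-dihydrobenzofuran-5-yl]ethenyl}boronic acid F8 and gives 40 directly.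

Further compounds

F1 | step 15 | 1,3-dioxoisoindolin-2-yl (2R,3R)-6-chloro-2-(4-methoxyphenyl)-2,3-dihydrobenzofuran-3-carboxylate | Clc1ccc2c(c1)O[C@@H](c1ccc(OC)cc1)[C@@H]2C(=O)ON1C(=O)c2ccccc2C1=O
F2 | step 15 | methyl (2S,3S)-4-iodo-6-methoxy-2-(4-methoxyphenyl)-2,3-dihydrobenzofuran-3-carboxylate | COc1cc(I)c2c(c1)O[C@H](c1ccc(OC)cc1)[C@H]2C(=O)OC
F3 | step 17 | 1,3-dioxoisoindolin-2-yl (2S,3S)-4-[(2R,3R)-6-chloro-2-(4-methoxyphenyl)-2,3-dihydrobenzofuran-3-yl]-6-methoxy-2-(4-methoxyphenyl)-2,3-dihydrobenzofuran-3-carboxylate | Clc1ccc2c(c1)O[C@@H](c1ccc(OC)cc1)[C@@H]2c1cc(OC)cc2c1[C@H](C(=O)ON1C(=O)c3ccccc3C1=O)[C@@H](c1ccc(OC)cc1)O2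
F4 | step 17 | (3,5-dimethoxyphenyl)zinc chloride | COc1cc([Zn]Cl)cc(OC)c1
F5 | step 27 | 5-[(2S,3S)-4-[(2R,3R)-6-chloro-2-(4-hydroxyphenyl)-2,3-dihydrobenzofuran-3-yl]-6-hydroxy-2-(4-hydroxyphenyl)-2,3-dihydrobenzofuran-3-yl]benzene-1,3-diol | Clc1ccc2c(c1)O[C@@H](c1ccc(O)cc1)[C@@H]2c1cc(O)cc2c1[C@H](c1cc(O)cc(O)c1)[C@@H](c1ccc(O)cc1)O2
F6 | step 27 | 5-[(2S,3S)-5-chloro-7-hydroxy-2-(4-hydroxyphenyl)-2,3-dihydrobenzofuran-3-yl]benzene-1,3-diol | Oc1cc(Cl)cc2c1O[C@H](c1ccc(O)cc1)[C@H]2c1cc(O)cc(O)c1
F7 | step 27 | MIDA boronate of {(E)-2-[(2S,3S)-3-(3,5-dihydroxyphenyl)-7-hydroxy-2-(4-hydroxyphenyl)-2,3-dihydrobenzofuran-5-yl]ethenyl}boronic acid | Oc1cc(/C=C/B3OC(=O)CN(C)CC(=O)O3)cc2c1O[C@H](c1ccc(O)cc1)[C@H]2c1cc(O)cc(O)c1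
F8 | step 27 | {(E)-2-[(2S,3S)-3-(3,5-dihydroxyphenyl)-7-hydroxy-2-(4-hydroxyphenyl)-2,3-dihydrobenzofuran-5-yl]ethenyl}boronic acid | Oc1cc(/C=C/B(O)O)cc2c1O[C@H](c1ccc(O)cc1)[C@H]2c1cc(O)cc(O)c1
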